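Target 30 ⇐ allylic sulfide 27 (Mislow–Evans [2,3] shift puts O on C5 and makes C4=C15) ⇐ ketone 25 (Saegusa–Ito oxidation gives the C2=C3 furanone bond) ⇐ alkynol 24 (cyclocarbonylation of the C6–OH/C7-ethynyl pair gives the cis-fused α-methylene lactone).
Key disconnection: the nine-membered oxonane ring (O–C3–C4–C5–C6–C7–C8–C9–C10, inside the 11-oxabicyclo[6.2.1]undecane core) is not cyclised; it is grown from the seven-membered 1,4-dioxepane ring (O–C3–C4–O'–C8–C9–C10) of enol ether 18 by a Claisen rearrangement (C4–O' breaks, C6–C7 forms, 7 → 9).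
Enabling feature: with C8 at the ketone level the oxonane holds the γ,δ-unsaturated ketone C8(=O)–C7–C6–C5=C4, the retron of the allyl vinyl ether C7=C8–O'–C4–C5=C6, of which C8, O' and C4 are ring atoms of the dioxepane; C6 and C7 come from the two enol ether geometries and the C4 carbinol.
18 ⇐ diyne 17 (7-exo-dig alkoxide addition) ⇐ enone 15 + PhSCH2MgCl (chelation sets C4) ⇐ cis-tetrahydrofuran 9 ⇐ bicyclic lactone 7 (alkoxycarbonylative cyclisation of anti-diol 6, from an asymmetric Mukaiyama aldol and an anti-selective reduction).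
Ring order: tetrahydrofuran (with a temporary γ-lactone) → dioxepane → oxonane (key step) → α-methylene-γ-lactone; the furanone double bond and the C5 hydroxyl come last.
Key step: step 14
Remark: C1–C15 are the germacrane locants of the target (lactone C6–O–C12(=O)–C11(=C13)–C7, ester on C8, CH3 (C14) and the ether oxygen to C3 on C10, C15 on C4) and are used for 7–30; CIP letters at C6 and C7 change along the route only because substituent priorities change.

Step 1
Reactants: 1 3-methylbut-3-en-2-one
Product: 2 2-methyl-3-(trimethylsilyloxy)buta-1,3-diene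
Conditions: TMSOTf, Et3N, Et2O, 0 °C
Reagents that add atoms: trimethylsilyl trifluoromethanesulfonate, C[Si](C)(C)OS(=O)(=O)C(F)(F)F
Why: Soft enolisation and O-silylation of the methyl ketone, whose methyl group is the only enolisable position, should give the 2-silyloxydiene (silyl enol ether formation).

Step 2
Reactants: 2 2-methyl-3-(trimethylsilyloxy)buta-1,3-diene; 3 [(4-methoxybenzyl)oxy]acetaldehyde
Product: 5 (S)-5-hydroxy-6-[(4-methoxybenzyl)oxy]-2-methylhex-1-en-3-one, via silyl ether 4 (not isolated)
Conditions: [Cu((S,S)-Ph-pybox)](SbF6)2 (5 mol%), CH2Cl2, −78 °C; then 1 M HCl, THF, 0 °C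
Reagents that add atoms: none
Why: Enantioselective Mukaiyama aldol addition in which the chiral divalent copper Lewis acid holds the aldehyde as a five-membered chelate through its ether oxygen and shields one face, so that the terminal carbon of the enol silane should add through an open transition state to give the (S)-carbinol (the later C3), this catalyst enantiomer being the one expected by analogy with benzyloxyacetaldehyde, before the silyl ether is cleaved on acidic work-up.

Step 3
Reactants: 5 (S)-5-hydroxy-6-[(4-methoxybenzyl)oxy]-2-methylhex-1-en-3-one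
Product: 6 (3S,5S)-6-[(4-methoxybenzyl)oxy]-2-methylhex-1-ene-3,5-diol
Conditions: Me4NBH(OAc)3, MeCN–AcOH (1:1), −30 °C
Reagents that add atoms: none
Why: Evans–Saksena reduction, in which the free hydroxyl exchanges onto boron and delivers hydride intramolecularly through a chair transition state, should give the 1,3-anti diol (new carbinol, the later C1) without conjugate reduction of the enone.

Step 4
Reactants: 6 (3S,5S)-6-[(4-methoxybenzyl)oxy]-2-methylhex-1-ene-3,5-diol
Product: 7 bicyclic lactone (1S,5S,7S)-7-{[(4-methoxybenzyl)oxy]methyl}-5-methyl-2,6-dioxabicyclo[3.3.0]octan-3-one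
Conditions: PdCl2 (10 mol%), CuCl2 (3 equiv), NaOAc (3 equiv), AcOH, CO (1 atm), rt
Reagents that add atoms: carbon monoxide, [C-]#[O+]
Why: Alkoxycarbonylative cyclisation of an ene-diol, in which the C3 hydroxyl adds 5-exo-trig to the methyl-bearing carbon (C10) of the alkene activated by divalent palladium, CO inserts into the CH2–Pd bond (C9) and the allylic C1 hydroxyl captures the acyl group, and because oxypalladation is reversible and only the adduct with C9 cis to the C1 oxygen can lactonise, the quaternary centre C10 is set from C1 while the anti diol places the C4 side chain cis to C9 on the tetrahydrofuran, CuCl2 returning zerovalent palladium to the divalent state.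

Step 5
Reactants: 7 bicyclic lactone
Product: 9 (2S,3S,5S)-5-{[(4-methoxybenzyl)oxy]methyl}-2-methyl-2-(prop-2-yn-1-yl)tetrahydrofuran-3-ol, via lactol 8 (not isolated)
Conditions: i-Bu2AlH, CH2Cl2, −78 °C; then MeOH, K2CO3, dimethyl (1-diazo-2-oxopropyl)phosphonate, rt
Reagents that add atoms: dimethyl (1-diazo-2-oxopropyl)phosphonate, CC(=O)C(=[N+]=[N-])P(=O)(OC)OC
Why: Half-reduction of the γ-lactone to the lactol and Seyferth–Gilbert homologation of its open hydroxy-aldehyde form with the Ohira–Bestmann reagent should turn the lactone carbonyl (C8) into the terminal alkyne C8≡C7 and free the C1 hydroxyl, with no stereocentre touched.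

Step 6
Reactants: 9 tetrahydrofuranol
Product: 10 tert-butyldimethylsilyl ether of 9
Conditions: TBSCl, imidazole, DMF, 0 °C to rt
Reagents that add atoms: tert-butyldimethylsilyl chloride, CC(C)(C)[Si](C)(C)Cl
Why: Silylation of the only free hydroxyl (C1) keeps it from adding to the diyne in step 13, where its 5-exo-dig closure would outrun the desired one (silyl ether formation).

Step 7
Reactants: 10 silyl ether
Product: 11 [(2S,4S,5S)-4-[(tert-butyldimethylsilyl)oxy]-5-methyl-5-(prop-2-yn-1-yl)tetrahydrofuran-2-yl]methanol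
Conditions: DDQ, CH2Cl2–pH 7 buffer, 0 °C
Reagents that add atoms: none
Why: DDQ abstracts hydride from the electron-rich benzylic ether and the oxocarbenium ion is hydrolysed, which should free the primary C4 hydroxyl without touching the silyl ether or the alkyne (oxidative cleavage of a 4-methoxybenzyl ether).

Step 8
Reactants: 11 primary alcohol
Product: 12 (2S,4S,5S)-4-[(tert-butyldimethylsilyl)oxy]-5-methyl-5-(prop-2-yn-1-yl)tetrahydrofuran-2-carbaldehyde
Conditions: Dess–Martin periodinane, CH2Cl2, 0 °C
Reagents that add atoms: none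
Why: Dess–Martin oxidation under non-basic conditions should give the α-alkoxy aldehyde without epimerising C3, and the aldehyde is used at once.

Step 9
Reactants: 12 aldehyde
Product: 13 propargylic alcohols (both C4 epimers)
Conditions: HC≡CMgBr (3 equiv), THF, −78 to −20 °C
Reagents that add atoms: ethynylmagnesium bromide, C#C[Mg]Br
Why: Grignard addition of the acetylide to the aldehyde brings in C5 and C6, the new carbinol centre C4 being formed without control, which does not matter because it is oxidised in step 10 (the terminal alkyne of 12 is only deprotonated and returns on work-up).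

Step 10
Reactants: 13 propargylic alcohols
Product: 15 (E)-β-alkoxy enone, via ynone 14 (not isolated)
Conditions: MnO2, CH2Cl2, rt; filter; then 4-methoxybenzyl alcohol, PMe3 (10 mol%), CH2Cl2, 0 °C
Reagents that add atoms: 4-methoxybenzyl alcohol, COc1ccc(CO)cc1
Why: MnO2 oxidises the propargylic alcohols to the ynone, and phosphine-catalysed conjugate addition of the alcohol (oxa-Michael addition to an ynone) should give the (E)-β-alkoxy enone under conditions mild enough to leave the α-alkoxy stereocentre C3 intact.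

Step 11
Reactants: 15 (E)-β-alkoxy enone
Product: 16 tertiary alcohol (4R)
Conditions: PhSCH2MgCl (3 equiv, from ClCH2SPh and Mg), CH2Cl2–THF, −78 °C
Reagents that add atoms: (phenylsulfanyl)methylmagnesium chloride, Cl[Mg]CSc1ccccc1
Why: Cram-chelate-controlled Grignard 1,2-addition, in which magnesium bridges the ketone oxygen and the tetrahydrofuran oxygen and the nucleophile enters from the face of the chelate that carries H-3 (anti to the ring CH2), should set the tertiary carbinol C4 and bring in C15 with the sulfur needed in step 22.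

Step 12
Reactants: 16 tertiary alcohol
Product: 17 diyne
Conditions: (bromoethynyl)triisopropylsilane, CuCl (5 mol%), NH2OH·HCl (cat.), n-BuNH2, H2O–CH2Cl2, 0 °C
Reagents that add atoms: (bromoethynyl)tri(propan-2-yl)silane, CC(C)[Si](C#CBr)(C(C)C)C(C)C
Why: Cadiot–Chodkiewicz coupling of the terminal alkyne with the bromoalkyne under monovalent copper catalysis should give the unsymmetrical conjugated diyne, which activates C8 towards nucleophiles and carries the later C11 and C13.

Step 13
Reactants: 17 diyne
Product: 18 dioxepane enol ether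
Conditions: KOt-Bu (20 mol%), THF, 0 °C to rt; pH 7 buffer
Reagents that add atoms: none
Why: The tertiary potassium alkoxide should add 7-exo-dig to the terminus C8 of the conjugated diyne, the only position that gives a delocalised propargyl/allenyl anion, and trans protonation (anti-hydroalkoxylation as in base-mediated cycloisomerisations of alkynols and additions of alkoxides to butadiynes) should give the (Z)-enyne enol ether, the cis-2,5-disubstituted tetrahydrofuran holding the C4 oxygen and C9 on one face so that the bridged seven-membered ring can close.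

Step 14
Reactants: 18 dioxepane enol ether
Product: 19 oxonane ketone
Conditions: toluene, N,O-bis(trimethylsilyl)acetamide (10 mol%, acid scavenger), 100 °C, sealed tube
Reagents that add atoms: none
Why: Thermal Claisen ([3,3]-sigmatropic) rearrangement of the allyl vinyl ether C7=C8–O–C4–C5=C6, in which C8, the ether oxygen and C4 are ring atoms of the dioxepane: the C4–O bond breaks, the C6–C7 bond forms and the oxygen leaves the ring as the C8 carbonyl, so the seven-membered ring becomes the nine-membered oxonane and the eight-membered ring C1–C2–C3–C4–O–C8–C9–C10 becomes the ten-membered carbocycle of the 11-oxabicyclo[6.2.1]undecene core. The closest known reaction type is the Claisen ring expansion of 2-alkylidene cyclic ethers that carry a vinyl group on the other carbon next to oxygen, which gives cycloalkenones enlarged by two atoms. Both new rings are thus closed by sigmatropic bond reorganisation inside a bridged bicycle and not by an end-to-end cyclisation, through a chair-like array in which C3 is pseudo-axial on C4, which is why C3 and C6 come out cis on the new C4=C5 bond. C6 and C7 are set together: the (E)-enol ether places the C6 oxygen pseudo-equatorial, the (Z)-enyne enol ether places the alkynyl group pseudo-axial, which gives the 6,7-anti pair that later closes to the cis-fused lactone, and the C4 carbinol configuration decides which faces are joined, so that C4 (destroyed) is transferred to C6 and C7 with the configurations of the target. The step needs the concerted chair pathway and not a boat or an ionisation and recombination of the tertiary, alkoxy- and sulfur-stabilised allylic ether: the large ring torsions of opposite sign about C8–O and O–C4 in the bridged dioxepane fit a chair and not a boat, the tertiary and 6-alkoxy substitution should lower the barrier enough for a non-polar, acid-free medium at about 100 °C, and the new C=O together with the relief of the bridged seven-membered ring makes the step irreversible.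

Step 15
Reactants: 19 oxonane ketone
Product: 20 C8 alcohol (8R)
Conditions: Zn(BH4)2, Et2O, −30 °C
Reagents that add atoms: none
Why: Zn(BH4)2 should reduce the ketone through a six-membered zinc chelate between the C8 carbonyl and the C6 ether oxygen, external hydride delivery giving the 1,3-syn (C6/C8) relationship, that is (8R), under neutral conditions that do not epimerise the α-alkynyl centre C7 (chelation-controlled reduction of a β-alkoxy ketone).

Step 16
Reactants: 20 C8 alcohol
Product: 21 isobutyrate
Conditions: (i-PrCO)2O, DMAP (cat.), Et3N, CH2Cl2, rt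
Reagents that add atoms: 2-methylpropanoic anhydride, CC(C)C(=O)OC(=O)C(C)C
Why: DMAP-catalysed acylation of the only free hydroxyl should install the C8 ester of the target with retention, no neighbouring hydroxyl being free to allow acyl migration.

Step 17
Reactants: 21 isobutyrate
Product: 22 C1 alcohol with terminal alkyne
Conditions: n-Bu4NF, THF, 0 °C to rt
Reagents that add atoms: none
Why: Fluoride should cleave the O–Si bond at C1 and the C–Si bond of the silylalkyne in one operation (fluoride desilylation), the hindered ester and the benzylic ether being stable.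

Step 18
Reactants: 22 C1 alcohol
Product: 23 C1 ketone
Conditions: Dess–Martin periodinane, CH2Cl2, rt
Reagents that add atoms: none
Why: Dess–Martin oxidation of the only free hydroxyl should give the tetrahydrofuran-3-one without oxidising the sulfide, which reacts much more slowly with this reagent.

Step 19
Reactants: 23 C1 ketone
Product: 24 alkynol (C6–OH)
Conditions: DDQ, CH2Cl2–pH 7 buffer, 0 °C
Reagents that add atoms: none
Why: Oxidative cleavage of the 4-methoxybenzyl ether should free the C6 hydroxyl under neutral conditions, so that the 1,3-related C8 ester does not migrate.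

Step 20
Reactants: 24 alkynol
Product: 25 α-methylene lactone
Conditions: PdCl2 (5 mol%), SnCl2 (5 mol%), PPh3 (10 mol%), CO (7 atm), MeCN, 75 °C
Reagents that add atoms: carbon monoxide, [C-]#[O+]
Why: Cyclocarbonylation of a homopropargylic alcohol, in which the C6 oxygen and CO form an alkoxycarbonyl–palladium species that adds syn across the alkyne (5-exo) and the vinyl–palladium bond is protonated, should give the α-methylene-γ-lactone directly, its cis ring fusion following from the C6/C7 configuration set in step 14.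

Step 21
Reactants: 25 α-methylene lactone
Product: 27 furanone, via silyl enol ether 26 (not isolated)
Conditions: TMSOTf, Et3N, CH2Cl2, 0 °C; then Pd(OAc)2 (1.1 equiv), MeCN, rt
Reagents that add atoms: none
Why: Saegusa–Ito oxidation, in which the C1 ketone can enolise only towards C2 (C10 is quaternary) and β-hydride elimination of H-3 from the C2-bound palladium enolate should give the 3(2H)-furanone, removing the temporary C3 stereocentre.

Step 22
Reactants: 27 furanone
Product: 30 target CNP0384113.2, via sulfoxide 28 (not isolated), via sulfenate 29 (not isolated)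
Conditions: m-CPBA (1.0 equiv), CH2Cl2, −78 °C; then P(OMe)3, MeOH, rt
Reagents that add atoms: 3-chloroperoxybenzoic acid, OOC(=O)c1cccc(Cl)c1
Why: Chemoselective oxidation of the sulfide gives the allylic sulfoxide, which equilibrates by Mislow–Evans [2,3]-sigmatropic rearrangement with the sulfenate that carries oxygen on C5 and the C4=C15 methylene, and the phosphite cleaves the S–O bond, the (5S) alcohol being expected from suprafacial delivery to the face of C5 anti to the C6–O bond, which is the least secure stereochemical element of the route.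

Compound list
1 | 3-methylbut-3-en-2-one | CC(=O)C(C)=C | starting material
2 | 2-methyl-3-(trimethylsilyloxy)buta-1,3-diene | C=C(C)C(=C)O[Si](C)(C)C | intermediate
3 | [(4-methoxybenzyl)oxy]acetaldehyde | O=CCOCc1ccc(OC)cc1 | starting material
4 | (S)-6-[(4-methoxybenzyl)oxy]-2-methyl-5-(trimethylsilyloxy)hex-1-en-3-one | C=C(C)C(=O)C[C@H](O[Si](C)(C)C)COCc1ccc(OC)cc1 | intermediate (not isolated)
5 | (S)-5-hydroxy-6-[(4-methoxybenzyl)oxy]-2-methylhex-1-en-3-one | C=C(C)C(=O)C[C@H](O)COCc1ccc(OC)cc1 | intermediate
6 | (3S,5S)-6-[(4-methoxybenzyl)oxy]-2-methylhex-1-ene-3,5-diol (1,3-anti) | C=C(C)[C@@H](O)C[C@H](O)COCc1ccc(OC)cc1 | intermediate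
7 | (1S,5S,7S)-7-{[(4-methoxybenzyl)oxy]methyl}-5-methyl-2,6-dioxabicyclo[3.3.0]octan-3-one (cis-fused; side chain cis to the lactone CH2) | O=C1C[C@]2(C)O[C@H](COCc3ccc(OC)cc3)C[C@@H]2O1 | intermediate
8 | (1S,5S,7S)-7-{[(4-methoxybenzyl)oxy]methyl}-5-methyl-2,6-dioxabicyclo[3.3.0]octan-3-ol (lactol, both anomers) | OC1C[C@]2(C)O[C@H](COCc3ccc(OC)cc3)C[C@@H]2O1 | intermediate (not isolated)
9 | (2S,3S,5S)-5-{[(4-methoxybenzyl)oxy]methyl}-2-methyl-2-(prop-2-yn-1-yl)tetrahydrofuran-3-ol | C#CC[C@]1(C)O[C@H](COCc2ccc(OC)cc2)C[C@@H]1O | intermediate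
10 | tert-butyl{[(2S,3S,5S)-5-{[(4-methoxybenzyl)oxy]methyl}-2-methyl-2-(prop-2-yn-1-yl)tetrahydrofuran-3-yl]oxy}dimethylsilane | C#CC[C@]1(C)O[C@H](COCc2ccc(OC)cc2)C[C@@H]1O[Si](C)(C)C(C)(C)C | intermediate
11 | [(2S,4S,5S)-4-[(tert-butyldimethylsilyl)oxy]-5-methyl-5-(prop-2-yn-1-yl)tetrahydrofuran-2-yl]methanol | C#CC[C@]1(C)O[C@H](CO)C[C@@H]1O[Si](C)(C)C(C)(C)C | intermediate
12 | (2S,4S,5S)-4-[(tert-butyldimethylsilyl)oxy]-5-methyl-5-(prop-2-yn-1-yl)tetrahydrofuran-2-carbaldehyde | C#CC[C@]1(C)O[C@H](C=O)C[C@@H]1O[Si](C)(C)C(C)(C)C | intermediate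
13 | 1-[(2S,4S,5S)-4-[(tert-butyldimethylsilyl)oxy]-5-methyl-5-(prop-2-yn-1-yl)tetrahydrofuran-2-yl]prop-2-yn-1-ol (both epimers at the carbinol carbon C4) | C#CC[C@]1(C)O[C@H](C(O)C#C)C[C@@H]1O[Si](C)(C)C(C)(C)C | intermediate
14 | 1-[(2S,4S,5S)-4-[(tert-butyldimethylsilyl)oxy]-5-methyl-5-(prop-2-yn-1-yl)tetrahydrofuran-2-yl]prop-2-yn-1-one | C#CC[C@]1(C)O[C@H](C(=O)C#C)C[C@@H]1O[Si](C)(C)C(C)(C)C | intermediate (not isolated)
15 | (E)-1-[(2S,4S,5S)-4-[(tert-butyldimethylsilyl)oxy]-5-methyl-5-(prop-2-yn-1-yl)tetrahydrofuran-2-yl]-3-[(4-methoxybenzyl)oxy]prop-2-en-1-one | C#CC[C@]1(C)O[C@H](C(=O)/C=C/OCc2ccc(OC)cc2)C[C@@H]1O[Si](C)(C)C(C)(C)C | intermediate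
16 | (2R,3E)-2-[(2S,4S,5S)-4-[(tert-butyldimethylsilyl)oxy]-5-methyl-5-(prop-2-yn-1-yl)tetrahydrofuran-2-yl]-4-[(4-methoxybenzyl)oxy]-1-(phenylsulfanyl)but-3-en-2-ol | C#CC[C@]1(C)O[C@H]([C@@](O)(CSc2ccccc2)/C=C/OCc2ccc(OC)cc2)C[C@@H]1O[Si](C)(C)C(C)(C)C | intermediate
17 | (2R,3E)-2-[(2S,4S,5S)-4-[(tert-butyldimethylsilyl)oxy]-5-methyl-5-[5-(triisopropylsilyl)penta-2,4-diyn-1-yl]tetrahydrofuran-2-yl]-4-[(4-methoxybenzyl)oxy]-1-(phenylsulfanyl)but-3-en-2-ol | CC(C)[Si](C(C)C)(C(C)C)C#CC#CC[C@]1(C)O[C@H]([C@@](O)(CSc2ccccc2)/C=C/OCc2ccc(OC)cc2)C[C@@H]1O[Si](C)(C)C(C)(C)C | intermediate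
18 | 3,9-dioxabicyclo[4.2.1]nonane enol ether: bridgeheads C3 (H) and C10 (CH3) joined by the furan oxygen and by C1(OTBS)–C2H2; four-atom bridge C9H2–C8[=C7H–C≡C–Si(i-Pr)3, Z]–O–C4[CH2SPh][(E)-CH=CH–O-4-methoxybenzyl]; (1S,3S,4R,10S) in germacrane locants | CC(C)[Si](C(C)C)(C(C)C)C#C/C=C1/C[C@]2(C)O[C@@H](C[C@@H]2O[Si](C)(C)C(C)(C)C)[C@@](CSc2ccccc2)(/C=C/OCc2ccc(OC)cc2)O1 | intermediate
19 | (1S,3S,4E,6S,7S,10S)-1-[(tert-butyldimethylsilyl)oxy]-3,10-epoxy-6-[(4-methoxybenzyl)oxy]-10-methyl-4-[(phenylsulfanyl)methyl]-7-[(triisopropylsilyl)ethynyl]cyclodec-4-en-8-one (germacrane locants; C3 and C6 cis across C4=C5) | COc1ccc(CO[C@@H]2[C@H](C#C[Si](C(C)C)(C(C)C)C(C)C)C(=O)C[C@]3(C)O[C@@H](C[C@@H]3O[Si](C)(C)C(C)(C)C)/C(CSc3ccccc3)=C\2)cc1 | intermediate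
20 | (1S,3S,4E,6S,7R,8R,10S)-1-[(tert-butyldimethylsilyl)oxy]-3,10-epoxy-6-[(4-methoxybenzyl)oxy]-10-methyl-4-[(phenylsulfanyl)methyl]-7-[(triisopropylsilyl)ethynyl]cyclodec-4-en-8-ol | COc1ccc(CO[C@@H]2[C@H](C#C[Si](C(C)C)(C(C)C)C(C)C)[C@H](O)C[C@]3(C)O[C@@H](C[C@@H]3O[Si](C)(C)C(C)(C)C)/C(CSc3ccccc3)=C\2)cc1 | intermediate
21 | 2-methylpropanoate (C8 ester) of 20, (1S,3S,4E,6S,7R,8R,10S) | COc1ccc(CO[C@@H]2[C@H](C#C[Si](C(C)C)(C(C)C)C(C)C)[C@H](OC(=O)C(C)C)C[C@]3(C)O[C@@H](C[C@@H]3O[Si](C)(C)C(C)(C)C)/C(CSc3ccccc3)=C\2)cc1 | intermediate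
22 | (1S,3S,4E,6S,7R,8R,10S)-3,10-epoxy-7-ethynyl-1-hydroxy-6-[(4-methoxybenzyl)oxy]-10-methyl-4-[(phenylsulfanyl)methyl]cyclodec-4-en-8-yl 2-methylpropanoate | COc1ccc(CO[C@@H]2[C@H](C#C)[C@H](OC(=O)C(C)C)C[C@]3(C)O[C@@H](C[C@@H]3O)/C(CSc3ccccc3)=C\2)cc1 | intermediate
23 | (3S,4E,6S,7R,8R,10S)-3,10-epoxy-7-ethynyl-6-[(4-methoxybenzyl)oxy]-10-methyl-1-oxo-4-[(phenylsulfanyl)methyl]cyclodec-4-en-8-yl 2-methylpropanoate | COc1ccc(CO[C@@H]2[C@H](C#C)[C@H](OC(=O)C(C)C)C[C@]3(C)O[C@@H](CC3=O)/C(CSc3ccccc3)=C\2)cc1 | intermediate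
24 | (3S,4E,6S,7S,8R,10S)-3,10-epoxy-7-ethynyl-6-hydroxy-10-methyl-1-oxo-4-[(phenylsulfanyl)methyl]cyclodec-4-en-8-yl 2-methylpropanoate | O[C@@H]1[C@H](C#C)[C@H](OC(=O)C(C)C)C[C@]2(C)O[C@@H](CC2=O)/C(CSc2ccccc2)=C\1 | intermediate
25 | (3S,4E,6S,7R,8R,10S)-3,10-epoxy-1-oxo-15-(phenylsulfanyl)germacra-4,11(13)-dien-12,6-olid-8-yl 2-methylpropanoate (cis-fused lactone) | C=C1C(=O)O[C@@H]2[C@H]1[C@H](OC(=O)C(C)C)C[C@]1(C)O[C@@H](CC1=O)/C(CSc1ccccc1)=C\2 | intermediate
26 | C1 trimethylsilyl enol ether of 25 (C1(OSiMe3)=C2) | C=C1C(=O)O[C@@H]2[C@H]1[C@H](OC(=O)C(C)C)C[C@]1(C)O[C@@H](C=C1O[Si](C)(C)C)/C(CSc1ccccc1)=C\2 | intermediate (not isolated)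
27 | (4E,6S,7R,8R,10S)-3,10-epoxy-1-oxo-15-(phenylsulfanyl)germacra-2,4,11(13)-trien-12,6-olid-8-yl 2-methylpropanoate | C=C1C(=O)O[C@@H]2[C@H]1[C@H](OC(=O)C(C)C)C[C@]1(C)OC(=CC1=O)/C(CSc1ccccc1)=C\2 | intermediate
28 | S-oxide of 27 (allylic sulfoxide, both configurations at sulfur) | C=C1C(=O)O[C@@H]2[C@H]1[C@H](OC(=O)C(C)C)C[C@]1(C)OC(=CC1=O)/C(CS(=O)c1ccccc1)=C\2 | intermediate (not isolated)
29 | (5S,6R,7R,8R,10S)-3,10-epoxy-1-oxo-5-[(phenylsulfanyl)oxy]germacra-2,4(15),11(13)-trien-12,6-olid-8-yl 2-methylpropanoate (sulfenate) | C=C1C(=O)O[C@@H]2[C@H]1[C@H](OC(=O)C(C)C)C[C@]1(C)OC(=CC1=O)C(=C)[C@@H]2OSc1ccccc1 | intermediate (not isolated)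
30 | (5S,6R,7R,8R,10S)-3,10-epoxy-5-hydroxy-1-oxogermacra-2,4(15),11(13)-trien-12,6-olid-8-yl 2-methylpropanoate (CNP0384113.2) | C=C1C(=O)O[C@@H]2[C@H]1[C@H](OC(=O)C(C)C)C[C@]1(C)OC(=CC1=O)C(=C)[C@@H]2O | target

Total step count: 22. Longest linear sequence: 22 steps (1 → 30; the route is linear, 3 enters in step 2).

Steps most likely to fail:

Step 13. The 7-exo-dig alkoxide addition may be slower than base-induced isomerisation of the skipped diyne to an allene, or the vinyl anion may be protonated without geometric control. The fallback changes the ring closure from anionic conjugate addition to electrophilic activation of the neutral alkynol: it sets out from 17, which is treated with Ph3PAuNTf2 (monovalent gold, 5 mol%) and 2,6-di-tert-butylpyridine in CH2Cl2 at rt. Anti-oxyauration of the diyne terminus and protodeauration should give the same (Z)-enol ether, so the fallback comes back to the route at 18 and makes no further compound (F0).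

Step 15. Hydride may be delivered to the other face of the C8 carbonyl, because the zinc chelate is distorted by the medium ring.

Step 22. Oxygen may be delivered to the other face of C5, because both sulfenate diastereomers can form and the preferred ring conformation is not secure. The fallback moves the stereocontrol from the sigmatropic shift to a carbonyl reduction. It sets out from 27; step 22 is run as written and the product, consisting largely of the (5R)-epimer of 30, F1, is oxidised with MnO2 (CH2Cl2, rt) to the cross-conjugated 5-ketone F2. Luche reduction of F2 (NaBH4, CeCl3·7H2O, MeOH, −78 °C), with hydride entering anti to the C6–O bond (Felkin–Anh control by the lactone oxygen), should give the 5,6-anti alcohol and so come back to the route at 30.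

Further compounds
F0 | step 13 | none | none
F1 | step 22 | (5R,6R,7R,8R,10S)-3,10-epoxy-5-hydroxy-1-oxogermacra-2,4(15),11(13)-trien-12,6-olid-8-yl 2-methylpropanoate (5-epimer of 30) | C=C1C(=O)O[C@@H]2[C@H]1[C@H](OC(=O)C(C)C)C[C@]1(C)OC(=CC1=O)C(=C)[C@H]2O
F2 | step 22 | (6R,7R,8R,10S)-3,10-epoxy-1,5-dioxogermacra-2,4(15),11(13)-trien-12,6-olid-8-yl 2-methylpropanoate (5-ketone) | C=C1C(=O)O[C@@H]2[C@H]1[C@H](OC(=O)C(C)C)C[C@]1(C)OC(=CC1=O)C(=C)C2=O
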